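The route rests on the aldol bond C2–C3 of the ten-membered carbocycle (C1–C10). A samarium(II)-mediated Reformatsky-type macro-aldol closes this ring last and sets C3 under control of the C4 methyl centre. It exploits the β-hydroxy ketone C1(=O)–C2H2–C3H(OH), whose ketone is flanked by quaternary C10, so only one enolate is possible. The precursor is an open chain: an α-bromomethyl ketone and an α-methyl aldehyde carried on the preformed α-methylene-γ-butyrolactone (ring O–C6–C7–C11–C12). That lactone comes from a Barbier coupling of a bromomethyl butenolide with a C8 aldehyde (C7 and C8 relayed from C6), followed by a Mitsunobu inversion that installs the angelate.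

Key step: step 15

Remark: locants are germacrane-type (C1 ketone, C2 CH2, C3 carbinol, C4 CHMe, C5 CH2, C6 lactone OCH, C7 ring-fusion CH, C8 angelate CH, C9 CH2, C10 C(Me)OAc, C11/C12/C13 lactone α-carbon, carbonyl and exocyclic CH2); the sense of induction of the chiral catalysts in steps 3 and 7 is assigned by analogy, and the antipodal ligand would be used if it proved opposite.

Step 1
Reactants: 1 (R)-3-bromo-2-methylpropan-1-ol
Product: 2 (R)-(3-bromo-2-methylpropoxy)(tert-butyl)dimethylsilane
Conditions: TBSCl, imidazole, CH2Cl2, 0 °C to rt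
Reagents that add atoms: tert-butyldimethylsilyl chloride, CC(C)(C)[Si](C)(C)Cl
Why: Imidazole-promoted silyl ether formation protects the future C3 oxygen; the purchased C4 stereocentre is not involved.

Step 2
Reactants: 2 (R)-(3-bromo-2-methylpropoxy)(tert-butyl)dimethylsilane
Product: 4 (S)-4-(tert-butyldimethylsilyloxy)-3-methylbutanal, via Grignard reagent 3 (not isolated)
Conditions: Mg, THF, rt; DMF, 0 °C; sat. aq. NH4Cl
Reagents that add atoms: N,N-dimethylformamide, CN(C)C=O
Why: Bouveault formylation of the primary Grignard reagent adds the C6 aldehyde carbon; C4 is β to both magnesium and the new carbonyl, so it cannot epimerise.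

Step 3
Reactants: 4 (S)-4-(tert-butyldimethylsilyloxy)-3-methylbutanal; 5 bromoethene
Product: 7 (3R,5S)-6-(tert-butyldimethylsilyloxy)-5-methylhex-1-en-3-ol, via trimethylsilyl ether 6 (not isolated)
Conditions: CrCl2 (10 mol %), chiral oxazoline–sulfonamide ligand (11 mol %), NiCl2 (2 mol %), Mn, TMSCl, LiCl, MeCN, rt; then aq. citric acid
Reagents that add atoms: none
Why: Catalytic asymmetric Nozaki–Hiyama–Kishi vinylation; the chiral chromium(III)–sulfonamide complex should deliver the vinyl group to one aldehyde face and so set the C6 carbinol (R) under catalyst control, the remote C4 centre having little influence.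

Step 4
Reactants: 7 (3R,5S)-6-(tert-butyldimethylsilyloxy)-5-methylhex-1-en-3-ol; 8 2-(bromomethyl)acrylic acid
Product: 9 (3R,5S)-6-(tert-butyldimethylsilyloxy)-5-methylhex-1-en-3-yl 2-(bromomethyl)acrylate
Conditions: DCC, DMAP (5 mol %), CH2Cl2, 0 °C
Reagents that add atoms: none
Why: Steglich esterification of the secondary allylic alcohol with retention at C6; low temperature and catalytic DMAP limit SN2′ attack on the allylic bromide.

Step 5
Reactants: 9 (3R,5S)-6-(tert-butyldimethylsilyloxy)-5-methylhex-1-en-3-yl 2-(bromomethyl)acrylate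
Product: 10 (R)-3-(bromomethyl)-5-[(S)-3-(tert-butyldimethylsilyloxy)-2-methylpropyl]furan-2(5H)-one
Conditions: Grubbs second-generation catalyst (5 mol %), CH2Cl2, 40 °C
Reagents that add atoms: none
Why: Ring-closing metathesis of the vinyl group with the 1,1-disubstituted acrylate closes the butenolide (lactone ring O–C6–C7–C11–C12) with loss of ethene and leaves C6 untouched.

Step 6
Reactants: 11 S-ethyl ethanethioate
Product: 12 [1-(ethylsulfanyl)ethenyloxy]trimethylsilane
Conditions: LDA, THF, −78 °C; TMSCl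
Reagents that add atoms: chlorotrimethylsilane, C[Si](C)(C)Cl
Why: Kinetic deprotonation of the thioester and O-silylation give the silyl ketene thioacetal (enol silane formation); no stereocentre is formed.

Step 7
Reactants: 12 [1-(ethylsulfanyl)ethenyloxy]trimethylsilane; 13 butane-2,3-dione
Product: 15 S-ethyl (R)-3-hydroxy-3-methyl-4-oxopentanethioate, via trimethylsilyl ether 14 (not isolated)
Conditions: [Cu((R,R)-t-Bu-box)](OTf)2 (10 mol %), THF, −78 °C; then 1 M HCl
Reagents that add atoms: none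
Why: Copper(II)–bis(oxazoline)-catalysed Mukaiyama aldol addition to the chelating 1,2-diketone; the square-planar chiral chelate shields one face of the bound ketone, which should set the C10 tertiary carbinol as R.

Step 8
Reactants: 15 S-ethyl (R)-3-hydroxy-3-methyl-4-oxopentanethioate
Product: 16 S-ethyl (R)-3-acetoxy-3-methyl-4-oxopentanethioate
Conditions: Ac2O, TMSOTf (2 mol %), CH2Cl2, −20 to 0 °C
Reagents that add atoms: acetic anhydride, CC(=O)OC(C)=O
Why: Lewis-acid-catalysed acetylation of the tertiary alcohol under non-basic conditions avoids E1cB elimination from the β-oxygenated thioester and leaves C10 unchanged.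

Step 9
Reactants: 16 S-ethyl (R)-3-acetoxy-3-methyl-4-oxopentanethioate
Product: 17 (R)-3-acetoxy-3-methyl-4-oxopentanal
Conditions: Et3SiH, 10% Pd/C, acetone, rt
Reagents that add atoms: none
Why: Fukuyama reduction (Pd-catalysed silane reduction of a thioester) gives the aldehyde at neutral pH without touching the ketone or the tertiary acetate.

Step 10
Reactants: 10 (R)-3-(bromomethyl)-5-[(S)-3-(tert-butyldimethylsilyloxy)-2-methylpropyl]furan-2(5H)-one; 17 (R)-3-acetoxy-3-methyl-4-oxopentanal
Product: 19 (3R,5S)-5-hydroxy-3-methyl-2-oxo-5-{(2R,3R)-2-[(2S)-3-(tert-butyldimethylsilyloxy)-2-methylpropyl]-4-methylidene-5-oxooxolan-3-yl}pentan-3-yl acetate, via allylzinc bromide 18 (not isolated)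
Conditions: Zn dust, THF/sat. aq. NH4Cl, 0 °C to rt
Reagents that add atoms: none
Why: Zinc Barbier allylation by the bromomethyl butenolide (SE2′) forms C7–C8 and unveils the exocyclic methylene; attack on C7 anti to the C6 side chain sets the trans lactone, and the chair Zimmerman–Traxler transition state with the aldehyde substituent equatorial sets C8 as the 8S carbinol.

Step 11
Reactants: 19 (3R,5S)-5-hydroxy-3-methyl-2-oxo-5-{(2R,3R)-2-[(2S)-3-(tert-butyldimethylsilyloxy)-2-methylpropyl]-4-methylidene-5-oxooxolan-3-yl}pentan-3-yl acetate; 20 angelic acid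
Product: 21 (1R,3R)-3-acetoxy-3-methyl-4-oxo-1-{(2R,3S)-2-[(2S)-3-(tert-butyldimethylsilyloxy)-2-methylpropyl]-4-methylidene-5-oxooxolan-3-yl}pentyl (2Z)-2-methylbut-2-enoate
Conditions: PPh3, DIAD, toluene, 0 °C to rt
Reagents that add atoms: none
Why: Mitsunobu esterification displaces the C8 alkoxyphosphonium by angelate in an SN2 step, inverting C8 to the required 8R configuration and installing the Z ester under neutral conditions that should not isomerise it.

Step 12
Reactants: 21 (1R,3R)-3-acetoxy-3-methyl-4-oxo-1-{(2R,3S)-2-[(2S)-3-(tert-butyldimethylsilyloxy)-2-methylpropyl]-4-methylidene-5-oxooxolan-3-yl}pentyl (2Z)-2-methylbut-2-enoate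
Product: 23 (1R,3R)-3-acetoxy-5-bromo-3-methyl-4-oxo-1-{(2R,3S)-2-[(2S)-3-(tert-butyldimethylsilyloxy)-2-methylpropyl]-4-methylidene-5-oxooxolan-3-yl}pentyl (2Z)-2-methylbut-2-enoate, via silyl enol ether 22 (not isolated)
Conditions: TMSOTf, Et3N, CH2Cl2, −20 °C; then NBS, NaHCO3, THF, −78 to 0 °C
Reagents that add atoms: N-bromosuccinimide, O=C1CCC(=O)N1Br
Why: Soft enolisation to the silyl enol ether (C2 is the only enolisable position of the ketone because C10 is quaternary) and electrophilic bromination with NBS give the bromomethyl ketone; no stereocentre is touched.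

Step 13
Reactants: 23 (1R,3R)-3-acetoxy-5-bromo-3-methyl-4-oxo-1-{(2R,3S)-2-[(2S)-3-(tert-butyldimethylsilyloxy)-2-methylpropyl]-4-methylidene-5-oxooxolan-3-yl}pentyl (2Z)-2-methylbut-2-enoate
Product: 24 (1R,3R)-3-acetoxy-5-bromo-1-{(2R,3S)-2-[(2S)-3-hydroxy-2-methylpropyl]-4-methylidene-5-oxooxolan-3-yl}-3-methyl-4-oxopentyl (2Z)-2-methylbut-2-enoate
Conditions: 48% aq. HF, MeCN, 0 °C
Reagents that add atoms: none
Why: Acidic fluoride cleavage of the primary silyl ether (desilylation) under conditions that the α-bromo ketone, the esters and the methylene lactone should tolerate.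

Step 14
Reactants: 24 (1R,3R)-3-acetoxy-5-bromo-1-{(2R,3S)-2-[(2S)-3-hydroxy-2-methylpropyl]-4-methylidene-5-oxooxolan-3-yl}-3-methyl-4-oxopentyl (2Z)-2-methylbut-2-enoate
Product: 25 (1R,3R)-3-acetoxy-5-bromo-3-methyl-1-{(2R,3S)-2-[(2S)-2-methyl-3-oxopropyl]-4-methylidene-5-oxooxolan-3-yl}-4-oxopentyl (2Z)-2-methylbut-2-enoate
Conditions: Dess–Martin periodinane, NaHCO3, CH2Cl2, 0 °C
Reagents that add atoms: none
Why: Buffered Dess–Martin oxidation should give the α-methyl aldehyde without epimerising C4.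

Step 15
Reactants: 25 (1R,3R)-3-acetoxy-5-bromo-3-methyl-1-{(2R,3S)-2-[(2S)-2-methyl-3-oxopropyl]-4-methylidene-5-oxooxolan-3-yl}-4-oxopentyl (2Z)-2-methylbut-2-enoate
Product: 28 CNP0141210.1 (3S,4S,6R,7S,8R,10R)-10-acetoxy-8-angeloyloxy-3-hydroxy-1-oxogermacr-11(13)-en-12,6-olide, via samarium enolate 26 (not isolated), via samarium aldolate 27 (not isolated)
Conditions: SmI2 (2.2 equiv) added dropwise, THF (2 mM), −78 °C; sat. aq. NH4Cl at −78 °C
Reagents that add atoms: none
Why: Two single-electron transfers from SmI2 cleave the C2–Br bond to give the regiodefined samarium(III) enolate 26, which adds to the C3 aldehyde through a samarium-bridged six-membered transition state to give aldolate 27 and, after cold protonation, the β-hydroxy ketone. The closest known reaction type is the SmI2-promoted intramolecular Reformatsky-type aldol cyclisation of ω-formyl α-halo carbonyl compounds, which is used for medium-ring carbocycles and lactones. The ten-membered carbocycle closes in a 10-(enolendo)-exo-trig mode. The new C3 stereocentre is controlled by the adjacent C4 methyl centre (Felkin–Anh: C5 arm anti to the incoming enolate, C4–H on the approach path), which should give the 3,4-syn (3S) carbinol. The step needs C–Br reduction ahead of reduction of the aldehyde, the α-acetoxy ketone and the methylene lactone, which the much faster electron transfer to an α-bromo ketone at −78 °C with only two equivalents of reductant should secure. It also needs cyclisation ahead of oligomerisation, secured by high dilution, the rigid lactone and the quaternary C10, while cold quenching prevents retro-aldol opening and dehydration.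

Compound list
1 | (R)-3-bromo-2-methylpropan-1-ol | BrC[C@H](C)CO | starting material
2 | (R)-(3-bromo-2-methylpropoxy)(tert-butyl)dimethylsilane | BrC[C@H](C)CO[Si](C)(C)C(C)(C)C | intermediate
3 | [(R)-3-(tert-butyldimethylsilyloxy)-2-methylpropyl]magnesium bromide | Br[Mg]C[C@H](C)CO[Si](C)(C)C(C)(C)C | intermediate
4 | (S)-4-(tert-butyldimethylsilyloxy)-3-methylbutanal | O=CC[C@H](C)CO[Si](C)(C)C(C)(C)C | intermediate
5 | bromoethene (vinyl bromide) | C=CBr | starting material
6 | (3R,5S)-6-(tert-butyldimethylsilyloxy)-5-methyl-3-(trimethylsilyloxy)hex-1-ene | C=C[C@H](O[Si](C)(C)C)C[C@H](C)CO[Si](C)(C)C(C)(C)C | intermediate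
7 | (3R,5S)-6-(tert-butyldimethylsilyloxy)-5-methylhex-1-en-3-ol | C=C[C@H](O)C[C@H](C)CO[Si](C)(C)C(C)(C)C | intermediate
8 | 2-(bromomethyl)acrylic acid | C=C(CBr)C(=O)O | starting material
9 | (3R,5S)-6-(tert-butyldimethylsilyloxy)-5-methylhex-1-en-3-yl 2-(bromomethyl)acrylate | C=C[C@H](OC(=O)C(=C)CBr)C[C@H](C)CO[Si](C)(C)C(C)(C)C | intermediate
10 | (R)-3-(bromomethyl)-5-[(S)-3-(tert-butyldimethylsilyloxy)-2-methylpropyl]furan-2(5H)-one | BrCC1=C[C@@H](C[C@H](C)CO[Si](C)(C)C(C)(C)C)OC1=O | intermediate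
11 | S-ethyl ethanethioate | CCSC(C)=O | starting material
12 | [1-(ethylsulfanyl)ethenyloxy]trimethylsilane | C=C(SCC)O[Si](C)(C)C | intermediate
13 | butane-2,3-dione | CC(=O)C(C)=O | starting material
14 | S-ethyl (R)-3-methyl-4-oxo-3-(trimethylsilyloxy)pentanethioate | CCSC(=O)C[C@@](C)(O[Si](C)(C)C)C(C)=O | intermediate
15 | S-ethyl (R)-3-hydroxy-3-methyl-4-oxopentanethioate | CCSC(=O)C[C@@](C)(O)C(C)=O | intermediate
16 | S-ethyl (R)-3-acetoxy-3-methyl-4-oxopentanethioate | CCSC(=O)C[C@@](C)(OC(C)=O)C(C)=O | intermediate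
17 | (R)-3-acetoxy-3-methyl-4-oxopentanal | O=CC[C@@](C)(OC(C)=O)C(C)=O | intermediate
18 | {[(R)-5-[(S)-3-(tert-butyldimethylsilyloxy)-2-methylpropyl]-2-oxo-2,5-dihydrofuran-3-yl]methyl}zinc bromide | Br[Zn]CC1=C[C@@H](C[C@H](C)CO[Si](C)(C)C(C)(C)C)OC1=O | intermediate
19 | (3R,5S)-5-hydroxy-3-methyl-2-oxo-5-{(2R,3R)-2-[(2S)-3-(tert-butyldimethylsilyloxy)-2-methylpropyl]-4-methylidene-5-oxooxolan-3-yl}pentan-3-yl acetate (8S alcohol) | C=C1C(=O)O[C@H](C[C@H](C)CO[Si](C)(C)C(C)(C)C)[C@H]1[C@@H](O)C[C@@](C)(OC(C)=O)C(C)=O | intermediate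
20 | angelic acid, (Z)-2-methylbut-2-enoic acid | C/C=C(/C)C(=O)O | starting material
21 | (1R,3R)-3-acetoxy-3-methyl-4-oxo-1-{(2R,3S)-2-[(2S)-3-(tert-butyldimethylsilyloxy)-2-methylpropyl]-4-methylidene-5-oxooxolan-3-yl}pentyl (2Z)-2-methylbut-2-enoate | C=C1C(=O)O[C@H](C[C@H](C)CO[Si](C)(C)C(C)(C)C)[C@H]1[C@H](OC(=O)/C(C)=C\C)C[C@@](C)(OC(C)=O)C(C)=O | intermediate
22 | trimethylsilyl enol ether of 21 at C1=C2 | C=C1C(=O)O[C@H](C[C@H](C)CO[Si](C)(C)C(C)(C)C)[C@H]1[C@H](OC(=O)/C(C)=C\C)C[C@@](C)(OC(C)=O)C(=C)O[Si](C)(C)C | intermediate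
23 | (1R,3R)-3-acetoxy-5-bromo-3-methyl-4-oxo-1-{(2R,3S)-2-[(2S)-3-(tert-butyldimethylsilyloxy)-2-methylpropyl]-4-methylidene-5-oxooxolan-3-yl}pentyl (2Z)-2-methylbut-2-enoate | C=C1C(=O)O[C@H](C[C@H](C)CO[Si](C)(C)C(C)(C)C)[C@H]1[C@H](OC(=O)/C(C)=C\C)C[C@@](C)(OC(C)=O)C(=O)CBr | intermediate
24 | (1R,3R)-3-acetoxy-5-bromo-1-{(2R,3S)-2-[(2S)-3-hydroxy-2-methylpropyl]-4-methylidene-5-oxooxolan-3-yl}-3-methyl-4-oxopentyl (2Z)-2-methylbut-2-enoate | C=C1C(=O)O[C@H](C[C@H](C)CO)[C@H]1[C@H](OC(=O)/C(C)=C\C)C[C@@](C)(OC(C)=O)C(=O)CBr | intermediate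
25 | (1R,3R)-3-acetoxy-5-bromo-3-methyl-1-{(2R,3S)-2-[(2S)-2-methyl-3-oxopropyl]-4-methylidene-5-oxooxolan-3-yl}-4-oxopentyl (2Z)-2-methylbut-2-enoate | C=C1C(=O)O[C@H](C[C@H](C)C=O)[C@H]1[C@H](OC(=O)/C(C)=C\C)C[C@@](C)(OC(C)=O)C(=O)CBr | intermediate
26 | diiodosamarium(III) enolate of 25 at C1=C2 | C=C1C(=O)O[C@H](C[C@H](C)C=O)[C@H]1[C@H](OC(=O)/C(C)=C\C)C[C@@](C)(OC(C)=O)C(=C)O[Sm](I)I | intermediate
27 | diiodosamarium(III) C3-alkoxide of 28 | C=C1C(=O)O[C@@H]2C[C@H](C)[C@@H](O[Sm](I)I)CC(=O)[C@](C)(OC(C)=O)C[C@@H](OC(=O)/C(C)=C\C)[C@@H]12 | intermediate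
28 | CNP0141210.1, (3S,4S,6R,7S,8R,10R)-10-acetoxy-8-angeloyloxy-3-hydroxy-1-oxogermacr-11(13)-en-12,6-olide | C=C1C(=O)O[C@@H]2C[C@H](C)[C@@H](O)CC(=O)[C@](C)(OC(C)=O)C[C@@H](OC(=O)/C(C)=C\C)[C@@H]12 | target

Total step count: 15. Longest linear sequence: 11 steps (steps 1–5 and 10–15, from 1); the aldehyde arm (steps 6–9) joins at step 10.

Steps most likely to fail

Step 15. The samarium(II) may over-reduce the α-acetoxy ketone or the aldehyde, the enolate may add to the methylene lactone, or the chain may oligomerise instead of closing. The fallback is a halogen-free, non-reductive closure that sets out from 21. Aqueous HF in MeCN would give the keto alcohol F1, and buffered Dess–Martin oxidation the keto aldehyde F2. TMSOTf and i-Pr2NEt in dilute CH2Cl2 at −78 °C (one-pot enol-silane formation and silyl-triflate-promoted intramolecular Mukaiyama aldol through an open transition state with the same Felkin bias) should then give the C3 trimethylsilyl ether F3. Dilute citric acid in THF would release 28, where the route is rejoined; steps 12–15 are bypassed.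

Step 11. The activated C8 alkoxyphosphonium may eliminate toward the conjugated diene, or a neighbouring ester carbonyl may participate and give retention instead of clean inversion. The fallback sets C8 directly instead of inverting it and sets out from 10. Pd-catalysed stannylation with hexabutylditin would give the allylstannane F4. Its BF3·OEt2-promoted addition to 17 at −78 °C (open antiperiplanar transition state, syn-selective, still anti to the C6 side chain) should give the 8R alcohol F5. Yamaguchi esterification with angelic acid 20 would convert F5 with retention into 21, where the route is rejoined.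

Step 10. The β-acetoxy aldehyde 17 may lose acetic acid by E1cB before it couples, or the acetyl group may migrate from O10 to the new C8 hydroxyl. The fallback carries C10–O as a silyl ether and acetylates late; it sets out from 14, isolated by non-acidic work-up. Fukuyama reduction would give the silyloxy aldehyde F6, and Barbier coupling with 10 the adduct F7. Mitsunobu esterification with 20 would give the angelate F8, aqueous citric acid the tertiary alcohol F9, and Ac2O/DMAP/Et3N the acetate 21, where the route is rejoined.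

Further compounds
F1 | step 15 | keto alcohol, 21 without the silyl group (free C3 hydroxyl) | C=C1C(=O)O[C@H](C[C@H](C)CO)[C@H]1[C@H](OC(=O)/C(C)=C\C)C[C@@](C)(OC(C)=O)C(C)=O
F2 | step 15 | keto aldehyde, C3 aldehyde analogue of 21 | C=C1C(=O)O[C@H](C[C@H](C)C=O)[C@H]1[C@H](OC(=O)/C(C)=C\C)C[C@@](C)(OC(C)=O)C(C)=O
F3 | step 15 | 3-O-trimethylsilyl ether of 28 | C=C1C(=O)O[C@@H]2C[C@H](C)[C@@H](O[Si](C)(C)C)CC(=O)[C@](C)(OC(C)=O)C[C@@H](OC(=O)/C(C)=C\C)[C@@H]12
F4 | step 11 | tributyl{[(R)-5-[(S)-3-(tert-butyldimethylsilyloxy)-2-methylpropyl]-2-oxo-2,5-dihydrofuran-3-yl]methyl}stannane | CCCC[Sn](CCCC)(CCCC)CC1=C[C@@H](C[C@H](C)CO[Si](C)(C)C(C)(C)C)OC1=O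
F5 | step 11 | 8R alcohol, C8 epimer of 19 | C=C1C(=O)O[C@H](C[C@H](C)CO[Si](C)(C)C(C)(C)C)[C@H]1[C@H](O)C[C@@](C)(OC(C)=O)C(C)=O
F6 | step 10 | (R)-3-methyl-4-oxo-3-(trimethylsilyloxy)pentanal | O=CC[C@@](C)(O[Si](C)(C)C)C(C)=O
F7 | step 10 | 10-O-trimethylsilyl analogue of 19 (8S alcohol) | C=C1C(=O)O[C@H](C[C@H](C)CO[Si](C)(C)C(C)(C)C)[C@H]1[C@@H](O)C[C@@](C)(O[Si](C)(C)C)C(C)=O
F8 | step 10 | 10-O-trimethylsilyl analogue of 21 (8R angelate) | C=C1C(=O)O[C@H](C[C@H](C)CO[Si](C)(C)C(C)(C)C)[C@H]1[C@H](OC(=O)/C(C)=C\C)C[C@@](C)(O[Si](C)(C)C)C(C)=O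
F9 | step 10 | 10-deacetyl 21 (tertiary alcohol) | C=C1C(=O)O[C@H](C[C@H](C)CO[Si](C)(C)C(C)(C)C)[C@H]1[C@H](OC(=O)/C(C)=C\C)C[C@@](C)(O)C(C)=O
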